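**Strategy.** The cis-fused cyclopentenone is traced back to a cyclobutanone lacking one CH2. Its ring-fusion methine (between the spiroketal carbon and the enone C=O) and the neighbouring tertiary carbinol carbon (on C5 of the phenalenone) are the two olefinic carbons of a 3-alkoxyindene, fused to 9-methoxyphenalen-1-one, whose C1 already is the naphthalene-1,8-dioxy ketal. Dichloroketene adds across this enol ether: one operation closes the four-membered ring, forms both C–C bonds and sets both stereocentres, the face being chosen by a 1-(2,4,6-triisopropylphenyl)ethyl ether on the enol oxygen. Dechlorination, CH2 insertion on the methylene side, desaturation and two deprotections complete the route.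

Key step: step 8

Locants: phenalenone numbering is used (C1 = ring carbonyl, C9 = oxygenated carbon); the five-membered ring fused at C5–C6 is numbered C1' (on C6, spiroketal carbon), C2' and C3' (on C5).

Assumption: the 3'-alkoxyindene is taken to react through its s-cis rotamer (O–CH bond syn to C2'=C3', carbinol C–H in the olefin plane); on this model the (R)-configured 1-(2,4,6-triisopropylphenyl)ethanol is the matched antipode and is used, and the (S)-antipode would deliver the enantiomeric series.

**Step 1**
Reactants: 1 2-bromo-6-methoxynaphthalene; 2 (3-ethoxy-3-oxopropyl)zinc bromide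
Product: 3 ethyl 3-(6-methoxynaphthalen-2-yl)propanoate
Conditions: Pd(OAc)2 (2 mol%), 2-dicyclohexylphosphino-2',6'-dimethoxybiphenyl, THF, 50 °C
Reagents that add atoms: none
Why: Negishi coupling of an aryl bromide with a commercial zinc homoenolate should install the three-carbon ester chain (future C3', C2', C1') in one operation; no stereocentre is formed.

**Step 2**
Reactants: 3 ethyl 3-(6-methoxynaphthalen-2-yl)propanoate; 4 3-chloropropanoyl chloride
Product: 5 ethyl 3-[5-(3-chloropropanoyl)-6-methoxynaphthalen-2-yl]propanoate
Conditions: AlCl3 (2.5 equiv.), CH2Cl2, −10 → 0 °C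
Reagents that add atoms: none
Why: Friedel–Crafts acylation under kinetic control should enter the alpha position next to the methoxy group (naphthalene C5), and the low temperature should keep the ortho methyl ether intact.

**Step 3**
Reactants: 5 ethyl 3-[5-(3-chloropropanoyl)-6-methoxynaphthalen-2-yl]propanoate
Product: 7 tetracyclic diketone (9-methoxy-2,3-dihydrophenalen-1-one carrying a C5–C6-fused cyclopentanone whose C1'=O sits on C6), via dihydrophenalenone ester 6 (not isolated)
Conditions: MeSO3H, 45 °C; then P2O5 added (about 8 wt% in MeSO3H), 70 °C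
Reagents that add atoms: none
Why: Two intramolecular Friedel–Crafts reactions in a fixed order: the 3-chloropropanoyl chain should first alkylate the peri carbon (naphthalene C4, the ortho carbon being blocked by OMe) to give the six-membered ketone ring of 6, and only then does P2O5 activate the ester for acylation at C1, the alpha position para to the new ring CH2; the order matters because an indanone carbonyl on C1 would deactivate C4.

**Step 4**
Reactants: 7 tetracyclic diketone
Product: 8 phenalenone indanone (9-methoxyphenalen-1-one carrying the C5–C6-fused cyclopentanone, C1'=O on C6)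
Conditions: DDQ (1.1 equiv.), 1,4-dioxane, 80 °C
Reagents that add atoms: none
Why: Quinone dehydrogenation of a 2,3-dihydrophenalen-1-one is driven by the extended conjugation of the phenalenone, whereas the cyclopentanone should stay untouched because an indenone gains no comparable stabilisation.

**Step 5**
Reactants: 8 phenalenone indanone; 9 naphthalene-1,8-diol
Product: 10 spiroketal (C1' of 8 converted into the naphthalene-1,8-dioxy ketal; C2' and C3' are CH2)
Conditions: p-TsOH·H2O (10 mol%), toluene, reflux, Dean–Stark trap, Ar, exclusion of light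
Reagents that add atoms: none
Why: Acid-catalysed ketalisation with azeotropic removal of water should take place only at the indanone carbonyl, since the phenalenone C=O is a vinylogous ester carbonyl that does not ketalise.

**Step 6**
Reactants: 10 spiroketal
Product: 11 keto spiroketal (10 with C3'=O)
Conditions: CrO3, 3,5-dimethylpyrazole, CH2Cl2, −20 °C
Reagents that add atoms: chromium trioxide, O=[Cr](=O)=O
Why: Benzylic C–H oxidation with the CrO3–dimethylpyrazole complex should convert C3'H2, the only benzylic methylene left, into the ketone under non-basic conditions that spare the base-labile beta-keto ketal.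

**Step 7**
Reactants: 11 keto spiroketal; 12 (R)-1-(2,4,6-triisopropylphenyl)ethanol
Product: 14 (R)-auxiliary enol ether (C2'=C3' with C3'–O–CH(CH3)Ar and C1' spiroketal), via dimethyl ketal 13 (not isolated)
Conditions: HC(OMe)3, PPTS (cat.), MeOH, 40 °C; evaporate; 12 (2 equiv.), PPTS (cat.), toluene, 90 °C, 5 Å molecular sieves
Reagents that add atoms: trimethyl orthoformate, COC(OC)OC (methoxy groups of 13 only)
Why: Acid-catalysed ketal exchange–elimination (the enol-ether-forming stage of the ketal Claisen, Saucy–Marbet type) should replace methanol by the chiral alcohol and lose the only available proton (C2'–H) while the sieves remove methanol; no enolate is involved, which matters because a C2' enolate would expel aryloxide from C1', and the C–O bond of the auxiliary is not touched, so its configuration is retained.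

**Step 8**
Reactants: 14 (R)-auxiliary enol ether; 15 trichloroacetyl chloride
Product: 17 (2'S,3'R)-cis-fused 2,2-dichloro-3-alkoxycyclobutanone (C2' bonded to the new C=O, C3' bonded to CCl2 and still bearing the (R)-auxiliary ether), via dichloroketene 16 (not isolated)
Conditions: zinc–copper couple, Et2O–DME, 0 → 20 °C, slow addition of 15, Ar, exclusion of light
Reagents that add atoms: none
Why: Dichloroketene 16, formed from 15 by zinc dechlorination, should add to the enol ether in a concerted but asynchronous [π2s+π2a] process in which the nucleophilic C2' bonds to the ketene carbonyl carbon ahead of C3'–CCl2 bond formation. The closest known reaction type is the auxiliary-controlled dichloroketene cycloaddition to enol ethers of 1-arylethanols. The four-membered ring is closed by a formal (2+2) addition that is suprafacial on C2'=C3', so the ring fusion can only be cis. Both new stereocentres (C2' S, C3' R) follow from the face of attack, which the (R)-auxiliary sets: in the s-cis rotamer the triisopropylphenyl group covers the face that would lead to the enantiomer, and the ketene enters past the methyl group. Regiochemistry is secured by the enol-ether polarisation, chemoselectivity by the electron-poor phenalenone C2=C3 bond being inert to ketenes and by zinc not reducing the enone in aprotic ether (DME binds ZnCl2 and spares the acid-labile ethers), and facial selectivity rests on the auxiliary alone because the spiroketal flanks both faces equally.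

**Step 9**
Reactants: 17 dichlorocyclobutanone
Product: 18 (2'S,3'R)-cis-fused cyclobutanone (ring C2'–C(=O)–CH2–C3')
Conditions: Zn dust, AcOH, TMEDA, EtOH, 0 °C
Reagents that add atoms: none
Why: Zinc reduction of an alpha,alpha-dichloroketone under amine-buffered conditions should remove both chlorines without beta-elimination of the alkoxy group; the C–Cl bonds are reduced far more readily than the phenalenone, and neither stereocentre is involved.

**Step 10**
Reactants: 18 cyclobutanone
Product: 19 (2'S,3'R)-cis-fused cyclopentanone (ring C2'–C(=O)–CH2–CH2–C3')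
Conditions: CH2N2, Et2O–MeOH, 0 °C
Reagents that add atoms: diazomethane, C=[N+]=[N-]
Why: Diazomethane ring expansion (Büchner–Curtius–Schlotterbeck type) should add to the strained carbonyl and shift the unhindered CH2 rather than the C2' methine, which is flanked by two quaternary carbons and carries the electron-withdrawing ketal; the strained ketone reacts much faster than the phenalenone or the product, and the migrating carbon is not stereogenic.

**Step 11**
Reactants: 19 cyclopentanone
Product: 21 (2'S,3'R)-cyclopentenone auxiliary ether (ring C2'–C(=O)–CH=CH–C3'), via trimethylsilyl enol ether 20 (not isolated)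
Conditions: LiN(SiMe3)2, Me3SiCl, THF, −78 °C; then Pd(OAc)2 (1.1 equiv.), MeCN, 20 °C
Reagents that add atoms: chlorotrimethylsilane, C[Si](C)(C)Cl (silyl group of 20 only)
Why: Kinetic deprotonation with in situ silylation should occur at the CH2 and not at the shielded C2' methine (whose enolate would expel aryloxide), and Saegusa–Ito oxidation of the resulting enol silane then gives the enone without touching the stereocentres.

**Step 12**
Reactants: 21 cyclopentenone auxiliary ether
Product: 22 9-O-methylspiropreussione B ((2'S,3'R), free tertiary alcohol at C3')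
Conditions: CF3CO2H, CH2Cl2, 0 °C
Reagents that add atoms: none
Why: Acidolysis of the auxiliary ether should proceed through the stabilised 1-arylethyl cation (E1 loss as the styrene), while the C3'–O bond is kept because a cation at C3' would be destabilised by the adjacent enone and ketal, so configuration at C3' is retained.

**Step 13**
Reactants: 22 9-O-methylspiropreussione B
Product: 23 spiropreussione B
Conditions: BCl3 (3 equiv.), CH2Cl2, −78 °C; then pH 7 buffer
Reagents that add atoms: none
Why: Chelation-assisted cleavage of the methyl ether peri to the phenalenone carbonyl by BCl3 should be much faster at low temperature than attack on the diaryl ketal, and the neutral work-up avoids base-induced opening of the beta-keto ketal.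

**Compound list**
1 | 2-bromo-6-methoxynaphthalene | COc1ccc2cc(Br)ccc2c1 | starting material
2 | (3-ethoxy-3-oxopropyl)zinc bromide | CCOC(=O)CC[Zn]Br | starting material
3 | ethyl 3-(6-methoxynaphthalen-2-yl)propanoate | CCOC(=O)CCc1ccc2cc(OC)ccc2c1 | intermediate
4 | 3-chloropropanoyl chloride | O=C(Cl)CCCl | starting material
5 | ethyl 3-[5-(3-chloropropanoyl)-6-methoxynaphthalen-2-yl]propanoate | CCOC(=O)CCc1ccc2c(C(=O)CCCl)c(OC)ccc2c1 | intermediate
6 | ethyl 3-(9-methoxy-1-oxo-2,3-dihydro-1H-phenalen-5-yl)propanoate | O=C1CCc2cc(CCC(=O)OCC)cc3ccc(OC)c1c23 | intermediate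
7 | tetracyclic diketone: 9-methoxy-2,3-dihydrophenalen-1-one with a cyclopentanone fused at C5–C6 (C1'=O on C6, C2'H2, C3'H2 on C5) | O=C1CCc2cc3c(c4ccc(OC)c1c24)C(=O)CC3 | intermediate
8 | phenalenone indanone: 9-methoxyphenalen-1-one with the same C5–C6-fused cyclopentanone | O=C1C=Cc2cc3c(c4ccc(OC)c1c24)C(=O)CC3 | intermediate
9 | naphthalene-1,8-diol | Oc1cccc2cccc(O)c12 | starting material
10 | spiroketal: C1' of 8 as spiro carbon of a naphtho[1,8-de][1,3]dioxine, C2'H2, C3'H2 | O=C1C=Cc2cc3c(c4ccc(OC)c1c24)C1(Oc2cccc4cccc(c24)O1)CC3 | intermediate
11 | keto spiroketal: 10 with C3'=O | O=C1C=Cc2cc3c(c4ccc(OC)c1c24)C1(Oc2cccc4cccc(c24)O1)CC3=O | intermediate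
12 | (R)-1-(2,4,6-triisopropylphenyl)ethanol | C[C@@H](O)c1c(C(C)C)cc(C(C)C)cc1C(C)C | starting material
13 | dimethyl ketal of 11 at C3' | O=C1C=Cc2cc3c(c4ccc(OC)c1c24)C1(Oc2cccc4cccc(c24)O1)CC3(OC)OC | intermediate
14 | enol ether: 9-methoxyphenalenone-fused 3'-alkoxyindene, C1' spiroketal, C2'=C3', C3'–O–CH(CH3)(2,4,6-triisopropylphenyl) with (R) at the ether carbon | O=C1C=Cc2cc3c(c4ccc(OC)c1c24)C1(Oc2cccc4cccc(c24)O1)C=C3O[C@H](C)c1c(C(C)C)cc(C(C)C)cc1C(C)C | intermediate
15 | trichloroacetyl chloride | O=C(Cl)C(Cl)(Cl)Cl | starting material
16 | dichloroketene | O=C=C(Cl)Cl | intermediate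
17 | (2'S,3'R)-cis-fused 2,2-dichloro-3-alkoxycyclobutanone: ring C2'H–C(=O)–CCl2–C3'(OR), R = (R)-auxiliary | O=C1C=Cc2cc3c(c4ccc(OC)c1c24)C1(Oc2cccc4cccc(c24)O1)[C@@H]1C(=O)C(Cl)(Cl)[C@]31O[C@H](C)c1c(C(C)C)cc(C(C)C)cc1C(C)C | intermediate
18 | (2'S,3'R)-cis-fused 3-alkoxycyclobutanone: ring C2'H–C(=O)–CH2–C3'(OR) | O=C1C=Cc2cc3c(c4ccc(OC)c1c24)C1(Oc2cccc4cccc(c24)O1)[C@@H]1C(=O)C[C@]31O[C@H](C)c1c(C(C)C)cc(C(C)C)cc1C(C)C | intermediate
19 | (2'S,3'R)-cis-fused cyclopentanone: ring C2'H–C(=O)–CH2–CH2–C3'(OR) | O=C1C=Cc2cc3c(c4ccc(OC)c1c24)C1(Oc2cccc4cccc(c24)O1)[C@@H]1C(=O)CC[C@]31O[C@H](C)c1c(C(C)C)cc(C(C)C)cc1C(C)C | intermediate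
20 | trimethylsilyl enol ether of 19: ring C2'H–C(OSiMe3)=CH–CH2–C3'(OR) | O=C1C=Cc2cc3c(c4ccc(OC)c1c24)C1(Oc2cccc4cccc(c24)O1)[C@@H]1C(O[Si](C)(C)C)=CC[C@]31O[C@H](C)c1c(C(C)C)cc(C(C)C)cc1C(C)C | intermediate
21 | (2'S,3'R)-cyclopentenone auxiliary ether: ring C2'H–C(=O)–CH=CH–C3'(OR) | O=C1C=Cc2cc3c(c4ccc(OC)c1c24)C1(Oc2cccc4cccc(c24)O1)[C@@H]1C(=O)C=C[C@]31O[C@H](C)c1c(C(C)C)cc(C(C)C)cc1C(C)C | intermediate
22 | 9-O-methylspiropreussione B: as 21 with free tertiary OH at C3' | O=C1C=Cc2cc3c(c4ccc(OC)c1c24)C1(Oc2cccc4cccc(c24)O1)[C@@H]1C(=O)C=C[C@]31O | intermediate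
23 | spiropreussione B: (S) at the ring-fusion methine C2', (R) at the carbinol carbon C3', cis-fused | O=C1C=Cc2cc3c(c4ccc(O)c1c24)C1(Oc2cccc4cccc(c24)O1)[C@@H]1C(=O)C=C[C@]31O | target

**Step count.** 13 steps in total; the route is fully linear, so the longest linear sequence is 13 steps from 1.

**Steps most likely to fail**

Step 7. The hindered alcohol may add too slowly to the oxocarbenium ion, so that exchange stalls at the methyl enol ether, or the benzylic C–O bond of the auxiliary may ionise under the acid. The fallback sets out from 11: triflation without enolate formation (Tf2O, 2,6-di-tert-butyl-4-methylpyridine, CH2Cl2, 0 °C) should give enol triflate F1. F1 is then joined to 12 by C–O cross-coupling (Pd2(dba)3, 2-(di-tert-butylphosphino)-2',4',6'-triisopropyl-3,6-dimethoxybiphenyl, Cs2CO3, toluene, 80 °C), returning to the route at 14.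

Step 8. Facial selectivity may erode if the rotamer population differs from the assumed one; the hindered trisubstituted enol ether may capture the ketene too slowly, so that the ketene oligomerises; or zinc may transfer an electron to the phenalenone. The fallback sets out from 14 and uses a keteniminium (2+2) cycloaddition with the salt made beforehand from N,N-dimethylacetamide, Tf2O and 2,4,6-collidine (CH2Cl2, −20 → 20 °C). The resulting cyclobutaniminium triflate F2 is hydrolysed with aqueous NaHCO3, returning to the route at 18 and bypassing step 9.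

Step 10. The C2' methine may migrate in competition with the methylene, or diazomethane may undergo dipolar addition to the phenalenone C2=C3 bond. The fallback sets out from 18 and uses Lewis-acid-catalysed insertion of Me3SiCHN2 (Sc(OTf)3 cat., toluene, −78 °C), in which catalyst and silyl group direct migration of the methylene. The alpha-silyl ketone F3 then rearranges by a 1,3-shift of silicon from carbon to oxygen, returning to the route at 20 (the Pd(OAc)2 stage of step 11) and dispensing with the amide base.

**Further compounds**
F1 | step 7 | enol triflate of 11 (C2'=C3', C3'–OSO2CF3) | O=C1C=Cc2cc3c(c4ccc(OC)c1c24)C1(Oc2cccc4cccc(c24)O1)C=C3OS(=O)(=O)C(F)(F)F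
F2 | step 8 | (2'R,3'R)-cis-fused N,N-dimethylcyclobutaniminium triflate (iminium carbon on C2', CH2 on C3') | O=C1C=Cc2cc3c(c4ccc(OC)c1c24)C1(Oc2cccc4cccc(c24)O1)[C@@H]1C(=[N+](C)C)C[C@]31O[C@H](C)c1c(C(C)C)cc(C(C)C)cc1C(C)C.[O-]S(=O)(=O)C(F)(F)F
F3 | step 10 | alpha-trimethylsilyl cyclopentanone (ring C2'H–C(=O)–CH(SiMe3)–CH2–C3'(OR), silyl-bearing carbon as a mixture) | O=C1C=Cc2cc3c(c4ccc(OC)c1c24)C1(Oc2cccc4cccc(c24)O1)[C@@H]1C(=O)C([Si](C)(C)C)C[C@]31O[C@H](C)c1c(C(C)C)cc(C(C)C)cc1C(C)C
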